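The runs were generated by integration from invented constants.

**Forward clock.** The epsilon run kept 87.3 % of its charge as starting material after 8.00 h, and the beta run kept 98.7 % after 50.0 h. In both runs target and starting material together make up about the whole charge.

| flask | starting material | temperature | remark | time |
|---|---|---|---|---|
| beta | 0.050 M | 25 °C | run made earlier |  |
| epsilon | 0.075 M | 58 °C | run made earlier |  |
| Wednesday's | 0.10 M | 10 °C |  | 6.0 d |
| Sunday's | 0.10 M | 50 °C |  | 6.0 d |
| Tuesday's | 0.10 M | 30 °C |  | 6.0 d |
| Saturday's | 0.10 M | 70 °C |  | 6.0 d |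

| run | time / h | target / % | starting material / % |
|---|---|---|---|
| beta | 2.50 | 0.1 | 100.3 |
| beta | 6.00 | 0.2 | 99.7 |
| beta | 12.0 | 0.3 | 99.2 |
| beta | 20.0 | 0.7 | 99.7 |
| beta | 25.0 | 0.6 | 98.9 |
| beta | 30.0 | 1.1 | 98.7 |
| beta | 50.0 | 0.8 | 98.7 |
| epsilon | 0.500 | 0.9 | 99.6 |
| epsilon | 1.00 | 1.4 | 97.9 |
| epsilon | 2.50 | 3.8 | 96.3 |
| epsilon | 4.00 | 6.6 | 93.4 |
| epsilon | 6.00 | 9.8 | 90.2 |
| epsilon | 8.00 | 12.0 | 87.3 |

(scatter of a reading: 0.3 percentage points)

- in a conversion other conformer counts as not yet reacted; third conformer counts as reacted
- a reading or a percentage of target counts all its forms, free or not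

- the flask that comes out highest in amount of target, in percent of the starting material charged, or "all alike" when all lie within 1.5 percentage points (Wednesday's / Sunday's / Tuesday's / Saturday's / all alike)
- target at the end, in percent of the starting material charged, Wednesday's
- target at the end, in percent of the starting material charged, Sunday's
- target at the end, in percent of the starting material charged, Tuesday's
- target at the end, in percent of the starting material charged, Saturday's

**Doubling interval.** Read as plain exponential decays, these two readings give rate constants of 0.0170 h⁻¹ and 2.62 × 10⁻⁴ h⁻¹. The second rests on a loss of 1.30 % with a scatter of 0.3 percentage points, so it is a rough reading. Between them lies the doubling interval, the temperature rise that doubles the rate constant: 5.48 K.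

**Upper bound.** By this reckoning of my own, Saturday's run lasts 11.1 time constants. Decay with no way back then gives >99.9 % target.

**Lower bound.** The symmetric case, with forward and backward steps equal, is the zero of the scale, and it stops at half the charge. This floor is taken, not proven.

**Tightening.** Both curves can be started from the 6.6 % read at 4.00 h. At 8.00 h the one-way curve gives 12.8 % and the symmetric curve 12.3 %, against a reading of 12.0 %. At this scatter neither curve falls away, so the bracket stays as wide as it is.

**Forecast.** It names Saturday's and gives 0.5 %, 55 %, 7 % and 88 % for Wednesday's, Sunday's, Tuesday's and Saturday's. Its 88 % lies inside the bracket, and of the hot flask it says “essentially complete unless a reversible equilibrium caps it”.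

**Result.** The flasks give 0.378 %, 53.6 %, 6.87 % and 73.2 %, so Saturday's comes out highest, 15 points below the forecast.

    starting material ⇌ other conformer (K = 1.91, k = 4.50 × 10⁻⁷ s⁻¹, Ea = 122 kJ mol⁻¹, ΔH = −32.0 kJ mol⁻¹)
    starting material ⇌ target (K = 1.88, k = 1.78 × 10⁻⁵ s⁻¹, Ea = 105 kJ mol⁻¹, ΔH = −17.0 kJ mol⁻¹)
    other conformer → isomer of the product (k = 2.41 × 10⁻⁵ s⁻¹, Ea = 106 kJ mol⁻¹)
    other conformer ⇌ third conformer (K = 1.50, k = 9.56 × 10⁻⁵ s⁻¹, Ea = 112 kJ mol⁻¹, ΔH = −50.0 kJ mol⁻¹)
    third conformer → third product (k = 3.66 × 10⁻⁶ s⁻¹, Ea = 126 kJ mol⁻¹)
    crystals ⇌ target, rate k6*(cs6 - [target]) while solid is left; crystals form when [target] > cs6 (solubility = 39.0 mM, k = 0.00232 s⁻¹)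
    (constants at 70 °C)

**Saturday's balance.** By the doubling interval Saturday's run holds 11.1 forward time constants, yet its starting material stood at 20.9 % after 3.00 d and 20.2 % after 6.00 d. Saturday's flask by then reads a balance (an equilibrium limit), no longer the forward clock. Without the backward run from target to starting material, the same flask gives 97.5 % instead of 73.2 %, which is a part of the story. Saturday's stands 73 points above Wednesday's, and with what the temperature does to the reaction of starting material to target taken away, that gap is −0.041 points, the largest single effect.

**Second flask.** A flask like Wednesday's kept at 35 °C lasts 0.133 time constants by the doubling interval, which gives 12.5 % target. The computed flask holds 12.9 %.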